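**Assumption:** the target has no stereocentre and no configurationally stable axis, so it is achiral and no stereocontrol is needed; the compound itself is the "single enantiomer".

**Retrosynthetic overview**
1. Target ⇐ global O-demethylation (BBr3) of its tri-O-methyl ether.
2. The pyranone ring (the only ring formed; both benzene rings are bought) ⇐ acid-catalysed enol lactonisation of a methyl 2-(2-oxoheptyl)benzoate.
3. That keto ester ⇐ intermolecular crossed Claisen-type condensation of a laterally lithiated o-toluate (vinylogous ester enolate) with N-methoxy-N-methylhexanamide; this is the key C–C bond (C3–C4 of the isocoumarin).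
4. The o-toluate diaryl ether ⇐ Cu-catalysed Ullmann C–O coupling of 2,4-dimethoxy-6-pentylphenol with methyl 2-bromo-4-methoxy-6-methylbenzoate.
5. Phenol ⇐ olivetol (methylation, Vilsmeier formylation, Dakin oxidation); bromobenzoate ⇐ 4-methoxy-2-methylaniline (bromination, Sandmeyer iodination, I/Mg exchange and methoxycarbonylation).

**Route**

Step 1
Reactants: 1 olivetol (5-pentylbenzene-1,3-diol)
Product: 2 1,3-dimethoxy-5-pentylbenzene
Conditions: MeI (2.5 equiv), K2CO3 (3 equiv), acetone, reflux
Reagents that add atoms: iodomethane CI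
Why: Williamson O-methylation of both phenols is a standard, high-yielding protection that survives every later step up to the final BBr3 cleavage.

Step 2
Reactants: 2 1,3-dimethoxy-5-pentylbenzene
Product: 4 2,4-dimethoxy-6-pentylbenzaldehyde, via aryl iminium chloride 3 (not isolated)
Conditions: POCl3 (1.5 equiv), DMF, 0 → 70 °C; then ice-water
Reagents that add atoms: N,N-dimethylformamide CN(C)C=O; water O
Why: Vilsmeier–Haack formylation of the resorcinol dimethyl ether goes para to one OMe and ortho to the other, next to the alkyl chain (as with orcinol dimethyl ether), and the minor 4-formyl isomer is removed by chromatography.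

Step 3
Reactants: 4 2,4-dimethoxy-6-pentylbenzaldehyde
Product: 6 2,4-dimethoxy-6-pentylphenol, via aryl formate 5 (not isolated)
Conditions: mCPBA (1.3 equiv), CH2Cl2, 0 °C → rt; aq NaHCO3/Na2S2O3 wash; then K2CO3 (cat.), MeOH, rt
Reagents that add atoms: 3-chloroperoxybenzoic acid OOC(=O)c1cccc(Cl)c1
Why: In this Dakin-type Baeyer–Villiger oxidation the electron-rich aryl group migrates to give the aryl formate, which mild methanolysis converts into the phenol.

Step 4
Reactants: 7 4-methoxy-2-methylaniline
Product: 8 2-bromo-4-methoxy-6-methylaniline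
Conditions: NBS (1.0 equiv), DMF, −10 → 0 °C
Reagents that add atoms: N-bromosuccinimide O=C1CCC(=O)N1Br
Why: Electrophilic aromatic bromination is directed by the free NH2, the strongest activator, to its only open ortho position (para is blocked by OMe).

Step 5
Reactants: 8 2-bromo-4-methoxy-6-methylaniline
Product: 10 1-bromo-2-iodo-5-methoxy-3-methylbenzene, via arenediazonium hydrogensulfate 9 (not isolated)
Conditions: NaNO2, aq H2SO4, MeCN, 0 °C; then KI, 0 °C → rt
Reagents that add atoms: potassium iodide [K+].[I-]
Why: Diazotisation followed by Sandmeyer-type iodide displacement (no copper needed) replaces NH2 by I with loss of N2.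

Step 6
Reactants: 10 1-bromo-2-iodo-5-methoxy-3-methylbenzene
Product: 12 methyl 2-bromo-4-methoxy-6-methylbenzoate, via arylmagnesium chloride 11 (not isolated)
Conditions: iPrMgCl·LiCl (1.1 equiv), THF, −30 °C; then ClCO2Me (2 equiv), −30 °C → rt
Reagents that add atoms: methyl chloroformate COC(=O)Cl
Why: Knochel iodine–magnesium exchange is selective for C–I over C–Br at −30 °C (no benzyne formation), and the aryl Grignard is acylated by the chloroformate to a hindered ester that does not react further.

Step 7
Reactants: 6 2,4-dimethoxy-6-pentylphenol; 12 methyl 2-bromo-4-methoxy-6-methylbenzoate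
Product: 13 methyl 2-(2,4-dimethoxy-6-pentylphenoxy)-4-methoxy-6-methylbenzoate
Conditions: CuI (10 mol%), picolinic acid (20 mol%), K3PO4 (2 equiv), DMSO, 90–100 °C, Ar
Reagents that add atoms: none
Why: Ullmann-type Cu(I)/picolinic acid C–O coupling, a system suited to hindered diaryl ethers, joins the electron-rich phenoxide to the ortho-ester-activated aryl bromide.

Step 8
Reactants: 14 hexanoyl chloride; 15 N,O-dimethylhydroxylamine hydrochloride
Product: 16 N-methoxy-N-methylhexanamide
Conditions: Et3N (2.2 equiv), CH2Cl2, 0 °C → rt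
Reagents that add atoms: none
Why: Simple N-acylation of the hydroxylamine by the acid chloride gives the Weinreb amide cleanly.

Step 9
Reactants: 13 methyl 2-(2,4-dimethoxy-6-pentylphenoxy)-4-methoxy-6-methylbenzoate; 16 N-methoxy-N-methylhexanamide
Product: 19 methyl 2-(2,4-dimethoxy-6-pentylphenoxy)-4-methoxy-6-(2-oxoheptyl)benzoate, via benzylic lithium species 17 (not isolated), via tetrahedral lithium alkoxide 18 (not isolated)
Conditions: LDA (1.3 equiv), THF, −78 °C, 30 min; then 16 (1.5 equiv), −78 → −20 °C; then 1 M HCl
Reagents that add atoms: none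
Why: Lateral deprotonation of the o-toluate gives a vinylogous ester enolate that is C-acylated by the Weinreb amide in an intermolecular crossed Claisen-type condensation; the chelated tetrahedral adduct (transient, racemic centre) blocks over-addition and collapses to the ketone on work-up.

Step 10
Reactants: 19 methyl 2-(2,4-dimethoxy-6-pentylphenoxy)-4-methoxy-6-(2-oxoheptyl)benzoate
Product: 20 8-(2,4-dimethoxy-6-pentylphenoxy)-6-methoxy-3-pentyl-1H-isochromen-1-one
Conditions: TsOH·H2O (0.2 equiv), toluene, reflux, 4 Å MS
Reagents that add atoms: none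
Why: Acid-catalysed enol lactonisation (the ketone enol oxygen attacks the ester with loss of MeOH) closes the conjugated pyranone ring and avoids the base-induced Dieckmann pathway to a naphthalenediol.

Step 11
Reactants: 20 8-(2,4-dimethoxy-6-pentylphenoxy)-6-methoxy-3-pentyl-1H-isochromen-1-one
Product: 21 8-(2,4-dihydroxy-6-pentylphenoxy)-6-hydroxy-3-pentyl-1H-isochromen-1-one (target)
Conditions: BBr3 (8 equiv), CH2Cl2, −78 °C → rt, 16 h; then ice-water
Reagents that add atoms: none
Why: BBr3 Lewis-acid ether cleavage removes all three aryl methyl ethers, while the diaryl ether and the enol lactone, which have no SN2-cleavable alkyl–O bond, are left intact.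

**Compound list**
1 | olivetol (5-pentylbenzene-1,3-diol) | CCCCCc1cc(O)cc(O)c1 | starting material
2 | 1,3-dimethoxy-5-pentylbenzene | CCCCCc1cc(OC)cc(OC)c1 | intermediate
3 | (2,4-dimethoxy-6-pentylbenzylidene)dimethyliminium chloride (formed in situ) | CCCCCc1cc(OC)cc(OC)c1C=[N+](C)C.[Cl-] | intermediate
4 | 2,4-dimethoxy-6-pentylbenzaldehyde | CCCCCc1cc(OC)cc(OC)c1C=O | intermediate
5 | 2,4-dimethoxy-6-pentylphenyl formate (formed in situ) | CCCCCc1cc(OC)cc(OC)c1OC=O | intermediate
6 | 2,4-dimethoxy-6-pentylphenol | CCCCCc1cc(OC)cc(OC)c1O | intermediate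
7 | 4-methoxy-2-methylaniline | COc1ccc(N)c(C)c1 | starting material
8 | 2-bromo-4-methoxy-6-methylaniline | COc1cc(C)c(N)c(Br)c1 | intermediate
9 | 2-bromo-4-methoxy-6-methylbenzenediazonium hydrogensulfate (formed in situ) | COc1cc(C)c([N+]#N)c(Br)c1.OS(=O)(=O)[O-] | intermediate
10 | 1-bromo-2-iodo-5-methoxy-3-methylbenzene | COc1cc(C)c(I)c(Br)c1 | intermediate
11 | (2-bromo-4-methoxy-6-methylphenyl)magnesium chloride (formed in situ) | COc1cc(C)c([Mg]Cl)c(Br)c1 | intermediate
12 | methyl 2-bromo-4-methoxy-6-methylbenzoate | COC(=O)c1c(C)cc(OC)cc1Br | intermediate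
13 | methyl 2-(2,4-dimethoxy-6-pentylphenoxy)-4-methoxy-6-methylbenzoate | COC(=O)c1c(C)cc(OC)cc1Oc1c(OC)cc(OC)cc1CCCCC | intermediate
14 | hexanoyl chloride | CCCCCC(=O)Cl | starting material
15 | N,O-dimethylhydroxylamine hydrochloride | CNOC.Cl | starting material
16 | N-methoxy-N-methylhexanamide | CCCCCC(=O)N(C)OC | intermediate
17 | benzylic lithium species of 13 (laterally lithiated toluate, formed in situ) | [Li]Cc1cc(OC)cc(Oc2c(OC)cc(OC)cc2CCCCC)c1C(=O)OC | intermediate
18 | tetrahedral lithium alkoxide adduct of 17 and 16 (formed in situ, racemic transient centre) | CCCCCC(O[Li])(Cc1cc(OC)cc(Oc2c(OC)cc(OC)cc2CCCCC)c1C(=O)OC)N(C)OC | intermediate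
19 | methyl 2-(2,4-dimethoxy-6-pentylphenoxy)-4-methoxy-6-(2-oxoheptyl)benzoate | CCCCCC(=O)Cc1cc(OC)cc(Oc2c(OC)cc(OC)cc2CCCCC)c1C(=O)OC | intermediate
20 | 8-(2,4-dimethoxy-6-pentylphenoxy)-6-methoxy-3-pentyl-1H-isochromen-1-one | CCCCCc1cc2cc(OC)cc(Oc3c(OC)cc(OC)cc3CCCCC)c2c(=O)o1 | intermediate
21 | 8-(2,4-dihydroxy-6-pentylphenoxy)-6-hydroxy-3-pentyl-1H-isochromen-1-one | CCCCCc1cc2cc(O)cc(Oc3c(O)cc(O)cc3CCCCC)c2c(=O)o1 | target

**Summary**
Total step count: 11.
Longest linear sequence: 7 steps (steps 1, 2, 3, 7, 9, 10, 11; the branch through steps 4, 5, 6, 7, 9, 10, 11 is equally long).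

**Steps most likely to fail, with fallbacks**

Step 7 (Ullmann coupling of a di-ortho-substituted phenol with an ortho-substituted bromobenzoate) is the first risk. The fallback sets out from 10 (with 6) and comes back at 13. It uses the carboxylate-accelerated Ullmann condensation of a free o-bromobenzoic acid. The Grignard 11, made from 10 as in step 6, is quenched with CO2 instead of methyl chloroformate to give 2-bromo-4-methoxy-6-methylbenzoic acid F1. F1 and phenol 6 are condensed with Cu powder/Cu2O and K2CO3 in DMF at 130 °C to give 2-(2,4-dimethoxy-6-pentylphenoxy)-4-methoxy-6-methylbenzoic acid F2. Esterification of F2 with MeI/K2CO3 in DMF gives 13.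

Step 9 (acylation of the toluate anion by an enolisable Weinreb amide) is the second risk, through proton transfer or self-condensation. The fallback sets out from 13 and comes back at 20. It goes through the homophthalic acid instead of the keto ester. Anion 17 (LDA, THF, −78 °C) is trapped with CO2, a fast and non-enolisable electrophile, to give 2-[3-(2,4-dimethoxy-6-pentylphenoxy)-5-methoxy-2-(methoxycarbonyl)phenyl]acetic acid F3. Saponification (KOH, aq EtOH, reflux; then HCl) gives 2-(carboxymethyl)-6-(2,4-dimethoxy-6-pentylphenoxy)-4-methoxybenzoic acid F4. Heating F4 with excess hexanoyl chloride 14 (neat, 190–200 °C) brings about C-acylation, decarboxylation and enol lactonisation in one operation and gives 20 directly.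

Step 10 (direct enol lactonisation of a hindered methyl ester) is the third risk, since it may be slow. The fallback sets out from 19 and comes back at 20. It goes through the free keto acid. The ester methyl group is removed by SN2 demethylation with LiI in pyridine at reflux, which is non-basic enough to avoid the Dieckmann route. This gives 2-(2,4-dimethoxy-6-pentylphenoxy)-4-methoxy-6-(2-oxoheptyl)benzoic acid F5, in equilibrium with its lactol. Cyclodehydration of F5 with TFAA in CH2Cl2 (0 °C → rt) gives 20.

**Further compounds**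
F1 | step 7 | 2-bromo-4-methoxy-6-methylbenzoic acid | COc1cc(C)c(C(=O)O)c(Br)c1
F2 | step 7 | 2-(2,4-dimethoxy-6-pentylphenoxy)-4-methoxy-6-methylbenzoic acid | COc1cc(C)c(C(=O)O)c(Oc2c(OC)cc(OC)cc2CCCCC)c1
F3 | step 9 | 2-[3-(2,4-dimethoxy-6-pentylphenoxy)-5-methoxy-2-(methoxycarbonyl)phenyl]acetic acid | COC(=O)c1c(CC(=O)O)cc(OC)cc1Oc1c(OC)cc(OC)cc1CCCCC
F4 | step 9 | 2-(carboxymethyl)-6-(2,4-dimethoxy-6-pentylphenoxy)-4-methoxybenzoic acid | OC(=O)Cc1cc(OC)cc(Oc2c(OC)cc(OC)cc2CCCCC)c1C(=O)O
F5 | step 10 | 2-(2,4-dimethoxy-6-pentylphenoxy)-4-methoxy-6-(2-oxoheptyl)benzoic acid | CCCCCC(=O)Cc1cc(OC)cc(Oc2c(OC)cc(OC)cc2CCCCC)c1C(=O)O
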